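Assumption: lehualide C has no stereocentres, so "single enantiomer" is taken to mean the single (E)-alkene isomer shown. The route is a design from known reaction types and has not been run.

## Retrosynthetic overview

1. C–S bond last: the thioacetate comes from a primary alcohol by Mitsunobu reaction with thioacetic acid.
2. The pyrone–CH2 to CH=C(Me) bond comes from Pd-catalysed coupling of a 6-(bromomethyl)-γ-pyrone with an (E)-alkenylalane. The alane is made by Zr-catalysed methylalumination of commercial undec-10-yn-1-ol, which sets the E-trisubstituted alkene.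
3. The bromomethyl pyrone comes from lateral (vinylogous) deprotonation and bromination of 2,3-dimethoxy-5,6-dimethyl-4-pyranone.
4. The only ring is formed once: a 3,5-diketo ester lactonises to a 4-hydroxy-2-pyranone, which is then O-methylated on the ring carbonyl to give the γ-pyrone.
5. The diketo ester comes from methyl methoxyacetate, propionyl chloride and an acetyl Weinreb amide (Claisen, then β-keto ester dianion acylation).

## Route

**Step 1**
Reactants: 1 methyl methoxyacetate; 2 propionyl chloride
Product: 3 methyl 2-methoxy-3-oxopentanoate (racemic, labile α-centre, of no consequence)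
Conditions: LDA (2 equiv), 1 (2 equiv), THF, −78 °C; then 2 (1 equiv), −78 → 0 °C; aq. NH4Cl
Reagents that add atoms: none (all heavy atoms come from 1 and 2)
Why: Crossed Claisen C-acylation of the chelated lithium enolate of an α-alkoxy ester by an acid chloride; the second equivalent of enolate absorbs the acidic β-keto ester proton.

**Step 2**
Reactants: 3 methyl 2-methoxy-3-oxopentanoate; 4 N-methoxy-N-methylacetamide
Product: 5 methyl 2-methoxy-4-methyl-3,5-dioxohexanoate (mixture of diastereomers and enol tautomers)
Conditions: LDA (2.2 equiv), THF, −78 → 0 °C; then 4, −78 → 0 °C; aq. NH4Cl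
Reagents that add atoms: none (all heavy atoms come from 3 and 4)
Why: Huckin–Weiler β-keto ester dianion reacts at the more nucleophilic γ-carbon (the ethyl CH2); the Weinreb amide gives a stable chelate, so the acidic product is not released until work-up.

**Step 3**
Reactants: 5 methyl 2-methoxy-4-methyl-3,5-dioxohexanoate
Product: 6 4-hydroxy-3-methoxy-5,6-dimethyl-2H-pyran-2-one
Conditions: DBU, PhMe, 80 °C; then 1 M HCl
Reagents that add atoms: none
Why: Base-mediated enol-lactonisation of a 3,5-diketo ester (C5 enol oxygen attacks the methyl ester, MeOH lost), the standard 4-hydroxy-α-pyrone synthesis.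

**Step 4**
Reactants: 6 4-hydroxy-3-methoxy-5,6-dimethyl-2H-pyran-2-one
Product: 7 2,3-dimethoxy-5,6-dimethyl-4H-pyran-4-one
Conditions: MeOTf (1.2 equiv), CH2Cl2, rt; aq. NaHCO3
Reagents that add atoms: methyl triflate, COS(=O)(=O)C(F)(F)F
Why: A hard methylating agent alkylates the lactone carbonyl oxygen of a 4-hydroxy-2-pyranone to give a 4-hydroxy-2-methoxypyrylium, which loses a proton on work-up to the 2-methoxy-γ-pyrone (regioselective O-methylation).

**Step 5**
Reactants: 7 2,3-dimethoxy-5,6-dimethyl-4H-pyran-4-one
Product: 8 6-(bromomethyl)-2,3-dimethoxy-5-methyl-4H-pyran-4-one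
Conditions: LiHMDS (1.05 equiv), THF, −78 °C; then cannulate into NBS (1.2 equiv), THF, −78 °C
Reagents that add atoms: N-bromosuccinimide, O=C1CCC(=O)N1Br
Why: Only the C6 methyl is vinylogously acidic (γ to the C4 carbonyl), so the dienolate forms there and is brominated at the exocyclic carbon; inverse addition limits dibromination and self-alkylation.

**Step 6**
Reactants: 9 undec-10-yn-1-ol; 8 6-(bromomethyl)-2,3-dimethoxy-5-methyl-4H-pyran-4-one
Product: 10 6-[(2E)-12-hydroxy-3-methyldodec-2-en-1-yl]-2,3-dimethoxy-5-methyl-4H-pyran-4-one
Conditions: 9 (1.5 equiv), Me3Al (3 equiv per alkyne), Cp2ZrCl2 (0.3 equiv), CH2Cl2, 0 °C → rt; evaporate excess Me3Al, THF; then 8 (1 equiv), Pd(PPh3)4 (5 mol%), rt; Rochelle salt work-up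
Reagents that add atoms: trimethylaluminium, C[Al](C)C
Why: Negishi Zr-catalysed carboalumination adds Me–Al syn across the terminal alkyne (the OH is masked in situ as its aluminium alkoxide), and Pd-catalysed coupling of the alkenylalane with the benzylic-type bromide proceeds with retention. The pyrone CH2 therefore ends up cis to the new methyl, which is the E isomer.

**Step 7**
Reactants: 10 6-[(2E)-12-hydroxy-3-methyldodec-2-en-1-yl]-2,3-dimethoxy-5-methyl-4H-pyran-4-one
Product: 11 lehualide C, S-[(10E)-12-(5,6-dimethoxy-3-methyl-4-oxo-4H-pyran-2-yl)-10-methyldodec-10-en-1-yl] ethanethioate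
Conditions: PPh3, DIAD, THF, 0 °C; then 10 and AcSH, 0 °C → rt
Reagents that add atoms: thioacetic acid, CC(=O)S
Why: Mitsunobu thioesterification of a primary alcohol with an acidic sulfur pronucleophile under neutral, mild conditions that leave the γ-pyrone and the skipped alkene untouched.

## Compound list

1 | methyl methoxyacetate | COCC(=O)OC | starting material
2 | propionyl chloride | CCC(Cl)=O | starting material
3 | methyl 2-methoxy-3-oxopentanoate | CCC(=O)C(OC)C(=O)OC | intermediate
4 | N-methoxy-N-methylacetamide | CC(=O)N(C)OC | starting material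
5 | methyl 2-methoxy-4-methyl-3,5-dioxohexanoate | CC(=O)C(C)C(=O)C(OC)C(=O)OC | intermediate
6 | 4-hydroxy-3-methoxy-5,6-dimethyl-2H-pyran-2-one | COC1=C(O)C(C)=C(C)OC1=O | intermediate
7 | 2,3-dimethoxy-5,6-dimethyl-4H-pyran-4-one | COc1oc(C)c(C)c(=O)c1OC | intermediate
8 | 6-(bromomethyl)-2,3-dimethoxy-5-methyl-4H-pyran-4-one | COc1oc(CBr)c(C)c(=O)c1OC | intermediate
9 | undec-10-yn-1-ol | C#CCCCCCCCCCO | starting material
10 | 6-[(2E)-12-hydroxy-3-methyldodec-2-en-1-yl]-2,3-dimethoxy-5-methyl-4H-pyran-4-one | COc1oc(C/C=C(\C)CCCCCCCCCO)c(C)c(=O)c1OC | intermediate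
11 | lehualide C | COc1oc(C/C=C(\C)CCCCCCCCCSC(C)=O)c(C)c(=O)c1OC | target

## Summary

Total steps: 7
Longest linear sequence: 7 (1 → 3 → 5 → 6 → 7 → 8 → 10 → 11); the side-chain partner 9 is used as purchased.

Three steps most likely to fail:

1. **Step 5, lateral bromination.** Risks are dibromination and alkylation of the dienolate by product 8. Fallback: carry the oxygen in from the start by acylating the dianion of 3 with N-methoxy-N-methyl-2-(benzyloxy)acetamide in place of 4. Then cyclise and methylate as before, hydrogenolyse the benzyl ether and convert the alcohol to 8 with CBr4/PPh3.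
2. **Step 6, one-pot carboalumination and Pd coupling.** Risks are competing methyl transfer from residual Me3Al, interference from the aluminium alkoxide, and sluggish coupling with the Lewis-basic pyrone. Fallback: quench the alane with I2 to isolate (E)-11-iodo-10-methylundec-10-en-1-ol and protect it as the TBS ether. Then reverse the polarity: convert 8 to the pyronylmethylzinc bromide (Zn, LiCl) and Negishi-couple it with the vinyl iodide, followed by desilylation.
3. **Step 4, regioselective O-methylation.** The risk is formation of the isomeric 3,4-dimethoxy-2-pyranone. Fallback: block the 4-OH first as its TBS ether, alkylate the lactone carbonyl with Me3OBF4, and release the γ-pyrone by desilylation of the resulting 2-methoxy-4-silyloxypyrylium salt.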